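The cyclohexane ring is closed last at C5–C6 (elemane numbering) by a nickel-catalysed alkylative cyclisation of an allenyl aldehyde with Me2Zn. The step exploits the cis-1,2 pair on this ring, O6 on C6 and the C4(=C3H2) unit on C5: in one operation the aldehyde carbon C6 bonds to the proximal allene carbon C5, the central allene carbon C4 receives C15 as methyl, and an oxanickelacycle forces O6 and C4 cis. The precursor is a cis-disubstituted α-methylene-γ-butyrolactone (C7, C8, C11, C12) with the formyl group on C7 and, on C8, the acylated C9 carbinol and the C10 quaternary carbon bearing methyl, vinyl and propa-1,2-dienyl groups.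

Key step: step 11

Remark on numbering: elemane numbering is used throughout. The ring is C5–C10; C10 carries the methyl and the vinyl group (C1=C2); C5 carries C4(=C3H2)–C15; C6 carries the angelate; C7 and C8 carry the lactone (C11(=C13H2)–C12(=O)–O8); C9 carries the (R)-2-methylbutanoate.

Assumption: the anti selectivity of the iridium-catalysed tert-(hydroxy)prenylation is taken to place the carbinol hydroxyl anti to the hydroxymethyl group when the chain is drawn through the vinyl group, which is the C9/C10 relationship of the target. (R)-Tol-BINAP is written for the ligand; its enantiomer would be used if it gave the mirror-image diol.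

Assumption: (R)-2-methylbutanoic acid and angelic acid are bought as single isomers.

Step 1
Reactants: 1 methyl acrylate; 2 (tert-butyldimethylsilyloxy)acetaldehyde
Product: 3 methyl 2-[2-(tert-butyldimethylsilyloxy)-1-hydroxyethyl]prop-2-enoate (racemic)
Conditions: DABCO (0.5 equiv), excess 1, neat, rt
Reagents that add atoms: none
Why: Morita–Baylis–Hillman reaction of an unhindered, activated α-silyloxy aldehyde; the carbinol centre forms as a racemate and is erased in step 2.

Step 2
Reactants: 3 Morita–Baylis–Hillman alcohol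
Product: 4 methyl (2Z)-2-(bromomethyl)-4-(tert-butyldimethylsilyloxy)but-2-enoate
Conditions: NBS, Me2S, CH2Cl2, 0 °C to rt
Reagents that add atoms: N-bromosuccinimide, O=C1CCC(=O)N1Br
Why: Corey–Kim-type activation of the allylic alcohol as an alkoxysulfonium salt and SN2' attack of bromide transpose the alkene; the ester should end trans to the CH2OTBS group (Z), the thermodynamically preferred geometry of 2-(bromomethyl)alk-2-enoates.

Step 3
Reactants: 5 2,2-dimethoxyethanol; 6 2-ethenyl-2-methyloxirane (isoprene monoxide, racemic)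
Product: 7 (2S,3R)-2-ethenyl-4,4-dimethoxy-2-methylbutane-1,3-diol
Conditions: π-allyl iridium C,O-benzoate complex preformed from [Ir(cod)Cl]2, (R)-Tol-BINAP, 4-cyano-3-nitrobenzoic acid and allyl acetate (5 mol%), K3PO4 (5 mol%), THF, 60 °C
Reagents that add atoms: none
Why: Iridium-catalysed transfer-hydrogenative tert-(hydroxy)prenylation: the alcohol is dehydrogenated to the aldehyde, the vinyl epoxide ionises to a π-allyl iridium alkoxide, and carbonyl addition through a closed chair transition state forms C9–C10; the allyl geometry in that chair sets the relative configuration (C9–OH anti to CH2OH) and the chiral bisphosphine sets the absolute configuration at C9 and the quaternary C10.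

Step 4
Reactants: 7 diol
Product: 8 (2R,3R)-2-ethenyl-3-hydroxy-4,4-dimethoxy-2-methylbutanal
Conditions: TEMPO (10 mol%), PhI(OAc)2, CH2Cl2, rt
Reagents that add atoms: none
Why: Oxoammonium (TEMPO) oxidation is selective for the primary alcohol; the aldehyde has a quaternary α-carbon and cannot epimerise.

Step 5
Reactants: 8 hydroxy aldehyde
Product: 9 (2R,3R)-2-ethenyl-4,4-dimethoxy-2-methyl-3-(triethylsilyloxy)butanal
Conditions: TESCl, imidazole, DMAP (cat.), CH2Cl2, 0 °C to rt
Reagents that add atoms: chlorotriethylsilane, CC[Si](Cl)(CC)CC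
Why: Silylation of the secondary hydroxyl blocks retro-aldol cleavage of the β-hydroxy aldehyde under the basic conditions of step 6; triethylsilyl is chosen because it is lost together with the acetal in step 8.

Step 6
Reactants: 9 silyl ether aldehyde
Product: 10 (3S,4R)-3-ethenyl-5,5-dimethoxy-3-methyl-4-(triethylsilyloxy)pent-1-yne
Conditions: dimethyl (1-diazo-2-oxopropyl)phosphonate, K2CO3, MeOH, 0 °C to rt
Reagents that add atoms: dimethyl (1-diazo-2-oxopropyl)phosphonate, COP(=O)(OC)C(=[N+]=[N-])C(C)=O
Why: Ohira–Bestmann (Seyferth–Gilbert) homologation of a non-enolisable aldehyde: the diazomethylphosphonate anion adds, the diazoalkene loses N2 and the alkylidene carbene rearranges to the terminal alkyne.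

Step 7
Reactants: 10 alkyne
Product: 12 (4S,5R)-4-ethenyl-6,6-dimethoxy-4-methyl-5-(triethylsilyloxy)hexa-1,2-diene, via propargylic amine 11 (not isolated)
Conditions: (CH2O)n, CuI (0.5 equiv), Cy2NH, 1,4-dioxane, reflux
Reagents that add atoms: paraformaldehyde (as formaldehyde), C=O
Why: Crabbé homologation: a copper-mediated Mannich reaction gives the propargylic amine, which fragments by 1,5-hydride transfer to the terminal allene and the imine; the quaternary C10 is not touched.

Step 8
Reactants: 12 allene acetal; 4 allylic bromide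
Product: 15 (4R,5R)-4-[(tert-butyldimethylsilyloxy)methyl]-5-[(1R,2S)-2-ethenyl-1-hydroxy-2-methylpenta-3,4-dien-1-yl]-3-methylideneoxolan-2-one, via hydroxy aldehyde 13 (not isolated), via dihydroxy ester 14 (not isolated)
Conditions: Amberlyst-15, THF/H2O, 40 °C, filter; then 4, In powder, THF/H2O, rt; then PPTS (cat.), toluene, 60 °C
Reagents that add atoms: water, O
Why: Acid cleaves the acetal and the triethylsilyl ether, and the free α-hydroxy aldehyde undergoes an indium-mediated Barbier allylation in water in which indium chelates the aldehyde oxygen and the C9 hydroxyl (Cram chelate, attack anti to C10, 8,9-syn diol) while the ester-chelated Z-allylindium reacts at its γ-carbon through a closed chair with CH2OTBS axial (7,8-syn), so that acid-catalysed closure of the γ-lactone on O8 should give the cis-4,5-disubstituted α-methylene lactone.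

Step 9
Reactants: 15 hydroxy lactone; 16 (2R)-2-methylbutanoic acid
Product: 17 (1R,2S)-1-[(2R,3R)-3-[(tert-butyldimethylsilyloxy)methyl]-4-methylidene-5-oxooxolan-2-yl]-2-ethenyl-2-methylpenta-3,4-dien-1-yl (2R)-2-methylbutanoate
Conditions: EDC·HCl, DMAP (cat.), CH2Cl2, rt
Reagents that add atoms: none
Why: Steglich esterification of the only free hydroxyl (C9–OH); carbodiimide activation at room temperature should not epimerise the α-centre of the acid, and the ester blocks lactol formation between O9 and the C6 aldehyde made in step 10.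

Step 10
Reactants: 17 silyl ether
Product: 19 (1R,2S)-2-ethenyl-1-[(2R,3S)-3-formyl-4-methylidene-5-oxooxolan-2-yl]-2-methylpenta-3,4-dien-1-yl (2R)-2-methylbutanoate, via primary alcohol 18 (not isolated)
Conditions: HF·pyridine, THF/pyridine, 0 °C; then DMP, CH2Cl2, 0 °C
Reagents that add atoms: none
Why: Fluoride cleaves the primary silyl ether and Dess–Martin oxidation of the crude alcohol gives the C6 aldehyde under neutral conditions, which avoids translactonisation of the free alcohol and epimerisation or β-elimination at C7; the aldehyde is used at once.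

Step 11
Reactants: 19 allenyl aldehyde
Product: 20 (3aR,4S,5S,6S,7R,7aR)-6-ethenyl-4-hydroxy-6-methyl-3-methylidene-2-oxo-5-(prop-1-en-2-yl)octahydro-1-benzofuran-7-yl (2R)-2-methylbutanoate (C6–OH cis to the C5 isopropenyl group and trans to C11)
Conditions: Ni(cod)2 (15 mol%), Me2Zn (2.5 equiv), THF, 0 °C; aq. NH4Cl
Reagents that add atoms: dimethylzinc, C[Zn]C
Why: Zerovalent nickel binds the aldehyde and the internal C5=C4 π bond of the allene and couples them oxidatively, forming the C5–C6 bond and a five-membered oxanickelacycle with nickel bound to O6 and C4; methyl transfer from Me2Zn to nickel and C–C reductive elimination then place the methyl (C15) on C4 and release the zinc alkoxide. The closest known reaction type is the nickel-catalysed three-component alkylative cyclisation of allenyl aldehydes with organozinc reagents, which gives cis-2-(alk-1-en-2-yl)cycloalkanols. The six-membered carbocycle closes in the exo mode on the proximal allene carbon (6-exo with respect to the C5=C4 π bond, which ends as the exocyclic C4=CH2). The C5/C6 cis relationship is enforced by the cis-fused oxanickelacycle, because O6 and C4 must sit on the same face to reach one nickel atom; the sense relative to C7–C10 should follow from a chair-like closure with the allenyl group equatorial (cis to the C10 methyl, trans to the C10 vinyl) and the metallacycle on the convex face anti to the lactone carbon C11, the alternative requiring the allene axial and syn to C11. The step needs chemoselectivity for the allene over the C10 vinyl group and the α-methylene lactone, which should come from the stronger binding and faster oxidative cyclisation of the allene held next to the aldehyde, and regioselectivity for the proximal allene carbon, which should come from the preference for the smaller ring.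

Step 12
Reactants: 20 cyclised alcohol; 21 angelic acid ((2Z)-2-methylbut-2-enoic acid)
Product: 23 (3aR,4S,5S,6S,7R,7aR)-6-ethenyl-6-methyl-3-methylidene-7-[(2R)-2-methylbutanoyloxy]-2-oxo-5-(prop-1-en-2-yl)octahydro-1-benzofuran-4-yl (2Z)-2-methylbut-2-enoate, via mixed anhydride 22 (not isolated)
Conditions: 21, 2,4,6-trichlorobenzoyl chloride, Et3N, toluene, rt; then 20, toluene, 80 °C
Reagents that add atoms: none
Why: Yamaguchi-type acylation through the preformed mixed anhydride without a nucleophilic catalyst, conditions chosen because they should avoid Z-to-E isomerisation of the angelate; only the C6 hydroxyl is free.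

Step 13
Reactants: 23 angelate with isopropenyl group
Product: 25 target, (3aR,4S,5R,6S,7R,7aR)-6-ethenyl-6-methyl-3-methylidene-7-[(2R)-2-methylbutanoyloxy]-2-oxo-5-(3-oxoprop-1-en-2-yl)octahydro-1-benzofuran-4-yl (2Z)-2-methylbut-2-enoate, via allylic alcohol 24 (not isolated)
Conditions: SeO2 (0.5 equiv), t-BuOOH, CH2Cl2, rt; then DMP, CH2Cl2, 0 °C
Reagents that add atoms: tert-butyl hydroperoxide, CC(C)(C)OO
Why: Selenium dioxide allylic oxidation (ene reaction, then [2,3]-sigmatropic shift) should take the methyl group of the 1,1-disubstituted isopropenyl alkene in preference to the hindered C5 methine and to the electron-poor angelate and methylene lactone, the vinyl group having no allylic hydrogen; Dess–Martin oxidation of the crude mixture converges alcohol and aldehyde to the enal.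

Compound list
1 | methyl acrylate | C=CC(=O)OC | starting material
2 | (tert-butyldimethylsilyloxy)acetaldehyde | O=CCO[Si](C)(C)C(C)(C)C | starting material
3 | methyl 2-[2-(tert-butyldimethylsilyloxy)-1-hydroxyethyl]prop-2-enoate (racemic) | C=C(C(=O)OC)C(O)CO[Si](C)(C)C(C)(C)C | intermediate
4 | methyl (2Z)-2-(bromomethyl)-4-(tert-butyldimethylsilyloxy)but-2-enoate | COC(=O)/C(CBr)=C/CO[Si](C)(C)C(C)(C)C | intermediate
5 | 2,2-dimethoxyethanol | COC(OC)CO | starting material
6 | 2-ethenyl-2-methyloxirane (isoprene monoxide, racemic) | CC1(C=C)CO1 | starting material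
7 | (2S,3R)-2-ethenyl-4,4-dimethoxy-2-methylbutane-1,3-diol | COC(OC)[C@H](O)[C@@](C)(C=C)CO | intermediate
8 | (2R,3R)-2-ethenyl-3-hydroxy-4,4-dimethoxy-2-methylbutanal | COC(OC)[C@H](O)[C@@](C)(C=C)C=O | intermediate
9 | (2R,3R)-2-ethenyl-4,4-dimethoxy-2-methyl-3-(triethylsilyloxy)butanal | COC(OC)[C@H](O[Si](CC)(CC)CC)[C@@](C)(C=C)C=O | intermediate
10 | (3S,4R)-3-ethenyl-5,5-dimethoxy-3-methyl-4-(triethylsilyloxy)pent-1-yne | COC(OC)[C@H](O[Si](CC)(CC)CC)[C@@](C)(C=C)C#C | intermediate
11 | (4S,5R)-N,N-dicyclohexyl-4-ethenyl-6,6-dimethoxy-4-methyl-5-(triethylsilyloxy)hex-2-yn-1-amine | COC(OC)[C@H](O[Si](CC)(CC)CC)[C@@](C)(C=C)C#CCN(C1CCCCC1)C1CCCCC1 | intermediate (not isolated)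
12 | (4S,5R)-4-ethenyl-6,6-dimethoxy-4-methyl-5-(triethylsilyloxy)hexa-1,2-diene | COC(OC)[C@H](O[Si](CC)(CC)CC)[C@@](C)(C=C)C=C=C | intermediate
13 | (2R,3S)-3-ethenyl-2-hydroxy-3-methylhexa-4,5-dienal | O=C[C@H](O)[C@@](C)(C=C)C=C=C | intermediate (not isolated)
14 | methyl (3R,4R,5R,6S)-3-[(tert-butyldimethylsilyloxy)methyl]-6-ethenyl-4,5-dihydroxy-6-methyl-2-methylidenenona-7,8-dienoate | C=C(C(=O)OC)[C@H](CO[Si](C)(C)C(C)(C)C)[C@@H](O)[C@H](O)[C@@](C)(C=C)C=C=C | intermediate (not isolated)
15 | (4R,5R)-4-[(tert-butyldimethylsilyloxy)methyl]-5-[(1R,2S)-2-ethenyl-1-hydroxy-2-methylpenta-3,4-dien-1-yl]-3-methylideneoxolan-2-one | C=C1C(=O)O[C@@H]([C@H](O)[C@@](C)(C=C)C=C=C)[C@H]1CO[Si](C)(C)C(C)(C)C | intermediate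
16 | (2R)-2-methylbutanoic acid | CC[C@@H](C)C(=O)O | starting material
17 | (1R,2S)-1-[(2R,3R)-3-[(tert-butyldimethylsilyloxy)methyl]-4-methylidene-5-oxooxolan-2-yl]-2-ethenyl-2-methylpenta-3,4-dien-1-yl (2R)-2-methylbutanoate | C=C1C(=O)O[C@@H]([C@H](OC(=O)[C@H](C)CC)[C@@](C)(C=C)C=C=C)[C@H]1CO[Si](C)(C)C(C)(C)C | intermediate
18 | (1R,2S)-2-ethenyl-1-[(2R,3R)-3-(hydroxymethyl)-4-methylidene-5-oxooxolan-2-yl]-2-methylpenta-3,4-dien-1-yl (2R)-2-methylbutanoate | C=C1C(=O)O[C@@H]([C@H](OC(=O)[C@H](C)CC)[C@@](C)(C=C)C=C=C)[C@H]1CO | intermediate (not isolated)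
19 | (1R,2S)-2-ethenyl-1-[(2R,3S)-3-formyl-4-methylidene-5-oxooxolan-2-yl]-2-methylpenta-3,4-dien-1-yl (2R)-2-methylbutanoate | C=C1C(=O)O[C@@H]([C@H](OC(=O)[C@H](C)CC)[C@@](C)(C=C)C=C=C)[C@H]1C=O | intermediate
20 | (3aR,4S,5S,6S,7R,7aR)-6-ethenyl-4-hydroxy-6-methyl-3-methylidene-2-oxo-5-(prop-1-en-2-yl)octahydro-1-benzofuran-7-yl (2R)-2-methylbutanoate | C=C[C@@]1(C)[C@H](C(=C)C)[C@H](O)[C@H]2C(=C)C(=O)O[C@H]2[C@@H]1OC(=O)[C@H](C)CC | intermediate
21 | angelic acid, (2Z)-2-methylbut-2-enoic acid | C/C=C(/C)C(=O)O | starting material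
22 | (2Z)-2-methylbut-2-enoic 2,4,6-trichlorobenzoic anhydride | C/C=C(/C)C(=O)OC(=O)c1c(Cl)cc(Cl)cc1Cl | intermediate (not isolated)
23 | (3aR,4S,5S,6S,7R,7aR)-6-ethenyl-6-methyl-3-methylidene-7-[(2R)-2-methylbutanoyloxy]-2-oxo-5-(prop-1-en-2-yl)octahydro-1-benzofuran-4-yl (2Z)-2-methylbut-2-enoate | C=C[C@@]1(C)[C@H](C(=C)C)[C@H](OC(=O)/C(C)=C\C)[C@H]2C(=C)C(=O)O[C@H]2[C@@H]1OC(=O)[C@H](C)CC | intermediate
24 | (3aR,4S,5S,6S,7R,7aR)-6-ethenyl-5-(3-hydroxyprop-1-en-2-yl)-6-methyl-3-methylidene-7-[(2R)-2-methylbutanoyloxy]-2-oxooctahydro-1-benzofuran-4-yl (2Z)-2-methylbut-2-enoate | C=C[C@@]1(C)[C@H](C(=C)CO)[C@H](OC(=O)/C(C)=C\C)[C@H]2C(=C)C(=O)O[C@H]2[C@@H]1OC(=O)[C@H](C)CC | intermediate (not isolated)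
25 | CNP0295282.1, (3aR,4S,5R,6S,7R,7aR)-6-ethenyl-6-methyl-3-methylidene-7-[(2R)-2-methylbutanoyloxy]-2-oxo-5-(3-oxoprop-1-en-2-yl)octahydro-1-benzofuran-4-yl (2Z)-2-methylbut-2-enoate | C=C[C@@]1(C)[C@H](C(=C)C=O)[C@H](OC(=O)/C(C)=C\C)[C@H]2C(=C)C(=O)O[C@H]2[C@@H]1OC(=O)[C@H](C)CC | target

Total step count: 13.
Longest linear sequence: 11 steps (steps 3 to 13); steps 1 and 2 make bromide 4, which enters in step 8.

Steps most likely to fail

Step 11 (key step). The nickel catalyst and Me2Zn may be diverted by π-binding to, or conjugate methylation of, the α-methylene lactone, and the oxidative cyclisation may show poor facial selectivity with respect to C7–C10. The fallback keeps the allene but closes the ring without a metal at the C–C bond-forming stage. It sets out from aldehyde 19: platinum-catalysed diboration of the terminal allene π bond (Pt(dba)2, PCy3, B2pin2, toluene, 50 °C) should give the (Z)-2,3-diborylallyl aldehyde F1, with C10 cis to the CH2Bpin group. Its allylboronate should add to the C6 aldehyde through a closed chair transition state, which translates the alkene geometry into the cis C5/C6 relationship and gives the hydroxy alkenylboronate F2 after aqueous work-up. Suzuki–Miyaura methylation of F2 (MeI, Pd(dppf)Cl2, CsF, THF, 50 °C) comes back to the route at compound 20.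

Step 12. Acylation of the axial C6 hydroxyl, flanked by two tertiary carbons and syn to the C10 methyl, may be too slow, and forcing conditions may isomerise the angelate to the tiglate. The fallback builds the Z-alkene on the molecule instead of transferring it. It sets out from alcohol 20: esterification with 2-[bis(2,2,2-trifluoroethoxy)phosphoryl]propanoic acid (DIC, DMAP, CH2Cl2) should give the phosphonate ester F3, and a Still–Gennari olefination with acetaldehyde (KN(SiMe3)2, 18-crown-6, THF, −78 °C) should form the (Z)-2-methylbut-2-enoate and come back to the route at compound 23.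

Step 13. The late allylic oxidation may stall, over-oxidise, or attack the C5 methine or the allylic positions of the angelate. The fallback replaces the selenium ene reaction by a halogenation–oxidation pair. It sets out from compound 23: ene-type chlorination with hypochlorous acid made in situ (Ca(OCl)2, solid CO2, CH2Cl2/H2O, 0 °C) should convert the electron-rich isopropenyl group selectively into the 2-(chloromethyl)allyl chloride F4, and amine N-oxide oxidation of the allylic chloride (Me3NO, NaI (cat.), DMSO, rt; Kornblum-type) comes back to the route at compound 25.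

Further compounds
F1 | step 11 | (1R,2S,3Z)-2-ethenyl-1-[(2R,3S)-3-formyl-4-methylidene-5-oxooxolan-2-yl]-2-methyl-4,5-bis(4,4,5,5-tetramethyl-1,3,2-dioxaborolan-2-yl)pent-3-en-1-yl (2R)-2-methylbutanoate | C=C1C(=O)O[C@@H]([C@H](OC(=O)[C@H](C)CC)[C@@](C)(C=C)/C=C(\CB2OC(C)(C)C(C)(C)O2)B2OC(C)(C)C(C)(C)O2)[C@H]1C=O
F2 | step 11 | 6-ethenyl-4-hydroxy-6-methyl-3-methylidene-2-oxo-5-[1-(4,4,5,5-tetramethyl-1,3,2-dioxaborolan-2-yl)ethenyl]octahydro-1-benzofuran-7-yl (2R)-2-methylbutanoate, ring configuration as in 20 | C=C[C@@]1(C)[C@H](C(=C)B3OC(C)(C)C(C)(C)O3)[C@H](O)[C@H]2C(=C)C(=O)O[C@H]2[C@@H]1OC(=O)[C@H](C)CC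
F3 | step 12 | 2-[bis(2,2,2-trifluoroethoxy)phosphoryl]propanoate ester of 20 at O6 (mixture at the phosphonate α-carbon) | C=C[C@@]1(C)[C@H](C(=C)C)[C@H](OC(=O)C(C)P(=O)(OCC(F)(F)F)OCC(F)(F)F)[C@H]2C(=C)C(=O)O[C@H]2[C@@H]1OC(=O)[C@H](C)CC
F4 | step 13 | 5-(3-chloroprop-1-en-2-yl) analogue of 23 (allylic chloride) | C=C[C@@]1(C)[C@H](C(=C)CCl)[C@H](OC(=O)/C(C)=C\C)[C@H]2C(=C)C(=O)O[C@H]2[C@@H]1OC(=O)[C@H](C)CC
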